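## Retrosynthetic overview

1. Feature: in the pyrrole (N1, C2-CO2Me, C3, C4, C5-H) the most crowded bond, C3-C4, joins two carbons that each carry a 5-bromoindol-3-yl ring (indole A on C3, indole B on C4). C3 adjoins the ester carbon C2 and C4 adjoins C5-H, so the ring splits into two indolyl-C-C=N halves, one at pyruvate level and one at acetaldehyde level.
2. Last disconnection: the pyrrole N-benzoyl group and both indole N-tosyl groups come off together by methanolysis.
3. Key disconnection: C3-C4 and N1-C5 are opened (retro Piloty-Robinson) to a mixed azine whose N-N bond ties the pyruvate imine to the aldimine. Forward, this is a [3,3] shift followed by cyclisation, with one nitrogen lost as benzamide.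
4. The azine comes from the pyruvate hydrazone and the indolylacetaldehyde. Both derive from one N-tosyl-5-bromoindole-3-carbaldehyde, by HWE olefination with acid unmasking and by Wittig homologation.
5. Ring order: both indoles are bought intact, and the pyrrole is the only ring formed, in the key step.

Key step: step 8

Assumption: the C=N bonds of the hydrazone and the azine are configurationally labile under the conditions used and their geometry does not affect the outcome, so they are drawn as the E forms. The sp3 centres of the transient intermediates of the key step are left undefined because they are lost on aromatisation.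

## Route

Step 1
Reactants: 1 5-bromo-1H-indole-3-carbaldehyde; 2 p-toluenesulfonyl chloride
Product: 3 5-bromo-1-tosyl-1H-indole-3-carbaldehyde
Conditions: NaH, DMF, 0 °C; then TsCl, 0 °C to rt
Reagents that add atoms: p-toluenesulfonyl chloride, Cc1ccc(cc1)S(=O)(=O)Cl
Why: N-sulfonylation of the sodium salt of the acidic 3-formylindole N-H is a standard protection, and the tosyl group later shields the indole nitrogen from benzoyl chloride and tames the ring so that the acetaldehyde and pyruvate derivatives can be handled.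

Step 2
Reactants: 3 5-bromo-1-tosyl-1H-indole-3-carbaldehyde; 4 (methoxymethyl)triphenylphosphonium chloride
Product: 5 5-bromo-3-(2-methoxyvinyl)-1-tosyl-1H-indole (E/Z mixture)
Conditions: 4 (1.3 equiv), KOtBu (1.2 equiv), THF, 0 °C; then 3, 0 °C to rt
Reagents that add atoms: (methoxymethyl)triphenylphosphonium chloride, COC[P+](c1ccccc1)(c1ccccc1)c1ccccc1.[Cl-]
Why: Wittig olefination of the non-enolisable aldehyde with the methoxymethylene ylide should give the enol ether as an E/Z mixture that needs no separation, and keeping the salt in slight excess over KOtBu leaves no free alkoxide to attack the sulfonamide.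

Step 3
Reactants: 5 5-bromo-3-(2-methoxyvinyl)-1-tosyl-1H-indole
Product: 6 2-(5-bromo-1-tosyl-1H-indol-3-yl)acetaldehyde
Conditions: 2 M aq. HCl, THF, 50 °C; used without storage
Reagents that add atoms: water, O
Why: Acid-catalysed enol ether hydrolysis (C-protonation, hydration of the oxocarbenium ion, loss of methanol) completes the one-carbon homologation, and the sulfonamide and the aryl bromide are inert to dilute acid.

Step 4
Reactants: 3 5-bromo-1-tosyl-1H-indole-3-carbaldehyde; 7 methyl 2-[(tert-butoxycarbonyl)amino]-2-(dimethoxyphosphoryl)acetate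
Product: 8 methyl (Z)-3-(5-bromo-1-tosyl-1H-indol-3-yl)-2-[(tert-butoxycarbonyl)amino]acrylate
Conditions: DBU, CH2Cl2, 0 °C to rt
Reagents that add atoms: methyl 2-[(tert-butoxycarbonyl)amino]-2-(dimethoxyphosphoryl)acetate, COC(=O)C(NC(=O)OC(C)(C)C)P(=O)(OC)OC
Why: Horner-Wadsworth-Emmons olefination with a phosphonoglycinate under DBU is the standard entry to protected dehydrotryptophans from N-protected indole-3-carbaldehydes and should give mainly the Z enamide, whose geometry is erased in the next step.

Step 5
Reactants: 8 methyl (Z)-3-(5-bromo-1-tosyl-1H-indol-3-yl)-2-[(tert-butoxycarbonyl)amino]acrylate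
Product: 10 methyl 3-(5-bromo-1-tosyl-1H-indol-3-yl)-2-oxopropanoate (in equilibrium with its enol), via enamino ester 9 (not isolated)
Conditions: TFA, CH2Cl2, rt; then 1 M aq. HCl, THF, rt, under N2
Reagents that add atoms: water, O
Why: Acidolysis of the Boc group frees the primary enamine 9, whose iminium tautomer is hydrolysed by aqueous acid to the α-keto ester (enamide hydrolysis as in the Erlenmeyer arylpyruvate synthesis) at room temperature, so the methyl ester and the tosyl group stay in place.

Step 6
Reactants: 10 methyl 3-(5-bromo-1-tosyl-1H-indol-3-yl)-2-oxopropanoate; 11 hydrazine hydrate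
Product: 12 methyl 3-(5-bromo-1-tosyl-1H-indol-3-yl)-2-hydrazonopropanoate
Conditions: N2H4·H2O (3 equiv), AcOH (3 equiv), MeOH/THF, 0 °C, slow addition of 10; aqueous wash
Reagents that add atoms: hydrazine hydrate, NN.O
Why: Hydrazone formation at the very electrophilic α-keto carbonyl outruns hydrazinolysis of the ester at 0 °C in buffered methanol, and slow addition of 10 to excess hydrazine together with the push-pull deactivation of the NH2 group in 12 should suppress ketazine formation.

Step 7
Reactants: 12 methyl 3-(5-bromo-1-tosyl-1H-indol-3-yl)-2-hydrazonopropanoate; 6 2-(5-bromo-1-tosyl-1H-indol-3-yl)acetaldehyde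
Product: 13 mixed azine methyl 3-(5-bromo-1-tosyl-1H-indol-3-yl)-2-{[2-(5-bromo-1-tosyl-1H-indol-3-yl)ethylidene]hydrazono}propanoate
Conditions: cat. AcOH, 4 Å molecular sieves, CH2Cl2, rt
Reagents that add atoms: none
Why: Acid-catalysed condensation of an N-unsubstituted hydrazone with an aldehyde is the standard stepwise synthesis of unsymmetrical azines, and removal of water by the sieves plus the absence of free hydrazine keeps the two halves from exchanging.

Step 8
Reactants: 13 mixed azine; 14 benzoyl chloride
Product: 18 methyl 1-benzoyl-3,4-bis(5-bromo-1-tosyl-1H-indol-3-yl)-1H-pyrrole-2-carboxylate, via bis(ene-hydrazide) 15 (not isolated), via bis(N-benzoylimine) 16 (not isolated), via benzamidopyrroline 17 (not isolated)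
Conditions: BzCl (2.5 equiv), dry pyridine, 0 °C to rt; then 160 °C (sealed vessel, microwave)
Reagents that add atoms: benzoyl chloride, O=C(Cl)c1ccccc1
Why: Proposed new method: the acyl chloride promoted Piloty-Robinson pyrrole synthesis, known for symmetrical azines of enolisable aldehydes, is extended here to a mixed α-imino ester/aldimine azine. Benzoylation of both azine nitrogens, with loss of the two indolyl-CH2 protons to pyridine, should give bis(ene-hydrazide) 15, in which both C=C bonds gain conjugation with an indole and one also with the ester. A chair-like 3,4-diaza-Cope [3,3] shift then exchanges the weak N-N bond for the congested C3-C4 bond and gives bis(N-benzoylimine) 16. The C2 acylimine tautomerises to the ester-conjugated enamide, whose nitrogen adds to the aldehyde-derived acylimine carbon C5 in a 5-exo-trig closure of the pyrrole ring (17), and loss of benzamide aromatises it. The two sp3 centres created at C3 and C4 vanish on tautomerisation and aromatisation, so no stereocontrol is required. The step needs cross-coupling rather than homo-coupling and a single regiochemistry: the N-N tether fixes the pairing before any C-C bond forms, each imine carbon has only one enolisable neighbour, closure by either nitrogen leads to the same pyrrole, and the tosyl groups keep the indole nitrogens away from benzoyl chloride.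

Step 9
Reactants: 18 methyl 1-benzoyl-3,4-bis(5-bromo-1-tosyl-1H-indol-3-yl)-1H-pyrrole-2-carboxylate
Product: 19 methyl 3,4-bis(5-bromo-1H-indol-3-yl)-1H-pyrrole-2-carboxylate (target)
Conditions: Cs2CO3 (excess), THF/MeOH 2:1, rt to 50 °C
Reagents that add atoms: none
Why: Base-mediated methanolysis should cleave the azolide-like N-benzoyl group at once and then both indole N-sulfonyl groups (Cs2CO3/MeOH detosylation, helped by the electron-withdrawing bromine atoms), while ester exchange at C2 with methoxide is degenerate.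

## Compound list

1 | 5-bromo-1H-indole-3-carbaldehyde | O=Cc1c[nH]c2ccc(Br)cc12 | starting material
2 | p-toluenesulfonyl chloride | Cc1ccc(cc1)S(=O)(=O)Cl | starting material
3 | 5-bromo-1-tosyl-1H-indole-3-carbaldehyde | O=Cc1cn(S(=O)(=O)c2ccc(C)cc2)c2ccc(Br)cc12 | intermediate
4 | (methoxymethyl)triphenylphosphonium chloride | COC[P+](c1ccccc1)(c1ccccc1)c1ccccc1.[Cl-] | starting material
5 | 5-bromo-3-(2-methoxyvinyl)-1-tosyl-1H-indole (E/Z mixture, E isomer drawn) | CO/C=C/c1cn(S(=O)(=O)c2ccc(C)cc2)c2ccc(Br)cc12 | intermediate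
6 | 2-(5-bromo-1-tosyl-1H-indol-3-yl)acetaldehyde | O=CCc1cn(S(=O)(=O)c2ccc(C)cc2)c2ccc(Br)cc12 | intermediate
7 | methyl 2-[(tert-butoxycarbonyl)amino]-2-(dimethoxyphosphoryl)acetate (racemic) | COC(=O)C(NC(=O)OC(C)(C)C)P(=O)(OC)OC | starting material
8 | methyl (Z)-3-(5-bromo-1-tosyl-1H-indol-3-yl)-2-[(tert-butoxycarbonyl)amino]acrylate | COC(=O)/C(NC(=O)OC(C)(C)C)=C/c1cn(S(=O)(=O)c2ccc(C)cc2)c2ccc(Br)cc12 | intermediate
9 | methyl (Z)-2-amino-3-(5-bromo-1-tosyl-1H-indol-3-yl)acrylate (not isolated) | COC(=O)/C(N)=C/c1cn(S(=O)(=O)c2ccc(C)cc2)c2ccc(Br)cc12 | intermediate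
10 | methyl 3-(5-bromo-1-tosyl-1H-indol-3-yl)-2-oxopropanoate | COC(=O)C(=O)Cc1cn(S(=O)(=O)c2ccc(C)cc2)c2ccc(Br)cc12 | intermediate
11 | hydrazine hydrate | NN.O | starting material
12 | methyl 3-(5-bromo-1-tosyl-1H-indol-3-yl)-2-hydrazonopropanoate (E form drawn) | COC(=O)/C(Cc1cn(S(=O)(=O)c2ccc(C)cc2)c2ccc(Br)cc12)=N/N | intermediate
13 | mixed azine of pyruvate 10 and aldehyde 6 (E,E form drawn) | COC(=O)/C(Cc1cn(S(=O)(=O)c2ccc(C)cc2)c2ccc(Br)cc12)=N/N=C/Cc1cn(S(=O)(=O)c2ccc(C)cc2)c2ccc(Br)cc12 | intermediate
14 | benzoyl chloride | O=C(Cl)c1ccccc1 | starting material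
15 | N,N'-dibenzoyl bis(ene-hydrazide) (not isolated) | COC(=O)/C(=C/c1cn(S(=O)(=O)c2ccc(C)cc2)c2ccc(Br)cc12)N(C(=O)c1ccccc1)N(C(=O)c1ccccc1)/C=C/c1cn(S(=O)(=O)c2ccc(C)cc2)c2ccc(Br)cc12 | intermediate
16 | methyl 2,5-bis(benzoylimino)-3,4-bis(5-bromo-1-tosyl-1H-indol-3-yl)pentanoate (not isolated, diastereomer mixture) | COC(=O)C(=NC(=O)c1ccccc1)C(c1cn(S(=O)(=O)c2ccc(C)cc2)c2ccc(Br)cc12)C(C=NC(=O)c1ccccc1)c1cn(S(=O)(=O)c2ccc(C)cc2)c2ccc(Br)cc12 | intermediate
17 | methyl 5-benzamido-1-benzoyl-3,4-bis(5-bromo-1-tosyl-1H-indol-3-yl)-4,5-dihydro-1H-pyrrole-2-carboxylate (not isolated, diastereomer mixture) | COC(=O)C1=C(c2cn(S(=O)(=O)c3ccc(C)cc3)c3ccc(Br)cc23)C(c2cn(S(=O)(=O)c3ccc(C)cc3)c3ccc(Br)cc23)C(NC(=O)c2ccccc2)N1C(=O)c1ccccc1 | intermediate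
18 | methyl 1-benzoyl-3,4-bis(5-bromo-1-tosyl-1H-indol-3-yl)-1H-pyrrole-2-carboxylate | COC(=O)c1n(C(=O)c2ccccc2)cc(-c2cn(S(=O)(=O)c3ccc(C)cc3)c3ccc(Br)cc23)c1-c1cn(S(=O)(=O)c2ccc(C)cc2)c2ccc(Br)cc12 | intermediate
19 | methyl 3,4-bis(5-bromo-1H-indol-3-yl)-1H-pyrrole-2-carboxylate | COC(=O)c1[nH]cc(-c2c[nH]c3ccc(Br)cc23)c1-c1c[nH]c2ccc(Br)cc12 | target

## Step count and risks

Total step count: 9.
Longest linear sequence: 7 steps (steps 1, 4, 5, 6, 7, 8, 9). The aldehyde branch (steps 2 and 3) joins at step 7.

**Risk 1: step 8 (labelled step).**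
- The second N-acylation may stall at the weakly nucleophilic, ester-conjugated imine nitrogen.
- The acylated aldimine half may fragment at the N-N bond.
- The mono-acylated ene-hydrazine may close in a 5-endo sense before the [3,3] shift.
- Chloride may demethylate the ester at the high temperature.

Fallback by known chemistry, setting out from 10 and returning at 19:
1. Deprotonation of 10 with NaH in THF and oxidative enolate coupling with half an equivalent of I2 would give the 1,4-diketone dimethyl 3,4-bis(5-bromo-1-tosyl-1H-indol-3-yl)-2,5-dioxohexanedioate F1.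
2. Paal-Knorr condensation with NH4OAc in AcOH would give dimethyl 3,4-bis(5-bromo-1-tosyl-1H-indol-3-yl)-1H-pyrrole-2,5-dicarboxylate F2.
3. Cs2CO3 in THF/MeOH would remove the tosyl groups to give dimethyl 3,4-bis(5-bromo-1H-indol-3-yl)-1H-pyrrole-2,5-dicarboxylate F3.
4. One equivalent of LiOH in THF/MeOH/water would desymmetrise F3 to 3,4-bis(5-bromo-1H-indol-3-yl)-5-(methoxycarbonyl)-1H-pyrrole-2-carboxylic acid F4, since the carboxylate formed slows the second hydrolysis.
5. Protodecarboxylation of this pyrrole-2-carboxylic acid in warm TFA would deliver 19.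

**Risk 2: step 7.**
- The halves may exchange by hydrolytic or hydrazone-transfer scrambling towards the symmetrical azines.
- The enolisable aldehyde may self-condense.
- The push-pull NH2 group may attack only sluggishly.

Fallback, setting out from 12 and returning at 13:
1. Oxidation of 12 with MnO2 in CH2Cl2 would give the diazo ester methyl 3-(5-bromo-1-tosyl-1H-indol-3-yl)-2-diazopropanoate F5.
2. Addition of PBu3 to the terminal nitrogen (Staudinger-Meyer reaction) would give the phosphazine methyl 3-(5-bromo-1-tosyl-1H-indol-3-yl)-2-[(tributylphosphoranylidene)hydrazono]propanoate F6.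
3. Aza-Wittig condensation of F6 with aldehyde 6 under neutral, water-free conditions would form 13 with no N-H hydrazone present to exchange.

**Risk 3: step 6.**
- Hydrazinolysis of the methyl ester may compete.
- Double condensation may lead to the symmetrical ketazine.
- The tosyl group may erode if the mixture warms.

Fallback, setting out from 10 and returning at 12: condensation of 10 with the mono-protected hydrazine tert-butyl carbazate (cat. AcOH, MeOH, rt), which can neither bridge two ketones nor readily attack the ester, would give methyl 3-(5-bromo-1-tosyl-1H-indol-3-yl)-2-[(tert-butoxycarbonyl)hydrazono]propanoate F7. Acidolysis with TFA in CH2Cl2 followed by neutralisation would then release 12.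

## Further compounds

F1 | step 8 | dimethyl 3,4-bis(5-bromo-1-tosyl-1H-indol-3-yl)-2,5-dioxohexanedioate (diastereomer mixture) | COC(=O)C(=O)C(c1cn(S(=O)(=O)c2ccc(C)cc2)c2ccc(Br)cc12)C(C(=O)C(=O)OC)c1cn(S(=O)(=O)c2ccc(C)cc2)c2ccc(Br)cc12
F2 | step 8 | dimethyl 3,4-bis(5-bromo-1-tosyl-1H-indol-3-yl)-1H-pyrrole-2,5-dicarboxylate | COC(=O)c1[nH]c(C(=O)OC)c(-c2cn(S(=O)(=O)c3ccc(C)cc3)c3ccc(Br)cc23)c1-c1cn(S(=O)(=O)c2ccc(C)cc2)c2ccc(Br)cc12
F3 | step 8 | dimethyl 3,4-bis(5-bromo-1H-indol-3-yl)-1H-pyrrole-2,5-dicarboxylate | COC(=O)c1[nH]c(C(=O)OC)c(-c2c[nH]c3ccc(Br)cc23)c1-c1c[nH]c2ccc(Br)cc12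
F4 | step 8 | 3,4-bis(5-bromo-1H-indol-3-yl)-5-(methoxycarbonyl)-1H-pyrrole-2-carboxylic acid | COC(=O)c1[nH]c(C(=O)O)c(-c2c[nH]c3ccc(Br)cc23)c1-c1c[nH]c2ccc(Br)cc12
F5 | step 7 | methyl 3-(5-bromo-1-tosyl-1H-indol-3-yl)-2-diazopropanoate | COC(=O)C(=[N+]=[N-])Cc1cn(S(=O)(=O)c2ccc(C)cc2)c2ccc(Br)cc12
F6 | step 7 | methyl 3-(5-bromo-1-tosyl-1H-indol-3-yl)-2-[(tributylphosphoranylidene)hydrazono]propanoate (E form drawn) | COC(=O)/C(Cc1cn(S(=O)(=O)c2ccc(C)cc2)c2ccc(Br)cc12)=N/N=P(CCCC)(CCCC)CCCC
F7 | step 6 | methyl 3-(5-bromo-1-tosyl-1H-indol-3-yl)-2-[(tert-butoxycarbonyl)hydrazono]propanoate (E form drawn) | COC(=O)/C(Cc1cn(S(=O)(=O)c2ccc(C)cc2)c2ccc(Br)cc12)=N/NC(=O)OC(C)(C)C
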